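**Plan**

- Retrosynthetic cuts: the five benzyl O–C bonds; then O1–C2 of the flavanone, with a tert-butyl ester on C3 as a removable activator; then the C3=CH(aryl) alkene and the C3–CO2tBu bond; then the diaryl ether bond between flavone C4' and the oxygen on flavanone C6; then the flavone to a chalcone. Both halves go back to 2',4',6'-trihydroxyacetophenone.
- Forward order: the flavone (rings A', C', B') is closed first from a 4-fluorochalcone. The future flavanone ring A is prepared as a 5'-hydroxylated acetophenone and joined to the flavone by SNAr. The side chain is then built by C-acylation and Knoevenagel condensation, and flavanone ring C is closed last.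
- Enabling feature: flavanone C2 is a benzylic ether carbon (O1–C2) that lies beta to the C4 ketone of ring C. This is the retron of a phenol oxygen adding to an arylidene ketone.
- Stereochemistry: the single stereocentre (C2, S) is set in the ring closure by a bifunctional cinchona-alkaloid thiourea and is not touched afterwards.

Key step: step 8

Assumption: the thiourea made from 9-amino-9-deoxy-epi-quinidine is taken as the pseudo-enantiomer that gives the 2S flavanone; if the sense of induction proves opposite, the quinine-derived pseudo-enantiomer replaces it and nothing else changes.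

**Route**

Step 1
Reactants: 1 2',4',6'-trihydroxyacetophenone
Product: 2 2'-hydroxy-4',6'-bis(benzyloxy)acetophenone
Conditions: BnBr (2.1 equiv), K2CO3 (2.2 equiv), DMF, 0 °C → rt
Reagents that add atoms: benzyl bromide, BrCc1ccccc1
Why: Williamson etherification, in which the para hydroxyl and one ortho hydroxyl are alkylated while the remaining ortho hydroxyl, hydrogen-bonded to the acetyl carbonyl, should stay free.

Step 2
Reactants: 2 2'-hydroxy-4',6'-bis(benzyloxy)acetophenone
Product: 4 2',5'-dihydroxy-4',6'-bis(benzyloxy)acetophenone, via aryl potassium sulfate 3 (not isolated)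
Conditions: K2S2O8, aq. NaOH, pyridine, 0 °C → rt; then aq. HCl, toluene, 80 °C
Reagents that add atoms: potassium peroxodisulfate, [K+].[K+].[O-]S(=O)(=O)OOS(=O)(=O)[O-]
Why: Elbs persulfate oxidation, in which the phenoxide of 2 is attacked by peroxodisulfate at the free carbon para to the phenolate oxygen (C5', between the two benzyloxy groups) and acid hydrolysis of sulfate 3 releases the hydroquinone, as established for 2-hydroxy-4,6-dialkoxyacetophenones.

Step 3
Reactants: 2 2'-hydroxy-4',6'-bis(benzyloxy)acetophenone; 5 4-fluorobenzaldehyde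
Product: 6 (E)-4-fluoro-2'-hydroxy-4',6'-bis(benzyloxy)chalcone
Conditions: KOH (aq.), EtOH/THF, rt
Reagents that add atoms: none
Why: Claisen–Schmidt condensation of the acetophenone enolate with a non-enolisable aryl aldehyde, where dehydration of the aldol to the conjugated E enone is the driving force and any flavanone formed alongside is converted equally in step 4.

Step 4
Reactants: 6 (E)-4-fluoro-2'-hydroxy-4',6'-bis(benzyloxy)chalcone
Product: 7 5,7-bis(benzyloxy)-4'-fluoroflavone
Conditions: I2 (10 mol%), DMSO, 120 °C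
Reagents that add atoms: none
Why: Iodine-catalysed oxidative cyclisation of a 2'-hydroxychalcone (oxa-Michael closure, alpha-iodination and loss of HI), with DMSO re-oxidising iodide so that the aromatic pyranone ring C' results.

Step 5
Reactants: 4 2',5'-dihydroxy-4',6'-bis(benzyloxy)acetophenone; 7 5,7-bis(benzyloxy)-4'-fluoroflavone
Product: 8 2'-hydroxy-4',6'-bis(benzyloxy)-5'-{4-[5,7-bis(benzyloxy)-4-oxo-4H-chromen-2-yl]phenoxy}acetophenone
Conditions: Cs2CO3 (2.5 equiv), DMSO, 100 °C, argon
Reagents that add atoms: none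
Why: Nucleophilic aromatic substitution (SNAr) at C4'–F, which is para to the chromone C2 so that the Meisenheimer charge is delocalised onto the pyranone carbonyl; the electron-rich, non-chelated 5'-phenoxide should react in preference to the acetyl-conjugated, chelated 2'-phenoxide, as in the selective 5-O-alkylation of 2,5-dihydroxyacetophenones.

Step 6
Reactants: 8 2'-hydroxy-4',6'-bis(benzyloxy)-5'-{4-[5,7-bis(benzyloxy)-4-oxo-4H-chromen-2-yl]phenoxy}acetophenone
Product: 9 tert-butyl 3-[2-hydroxy-4,6-bis(benzyloxy)-5-{4-[5,7-bis(benzyloxy)-4-oxo-4H-chromen-2-yl]phenoxy}phenyl]-3-oxopropanoate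
Conditions: LiN(SiMe3)2 (3.3 equiv), THF, −78 °C; Boc2O (1.1 equiv), −78 → 0 °C; aq. NH4Cl
Reagents that add atoms: di-tert-butyl dicarbonate, CC(C)(C)OC(=O)OC(=O)OC(C)(C)C
Why: Claisen-type C-acylation of the phenoxide–enolate dianion, in which the third equivalent of base deprotonates the beta-keto ester as it forms, the flavone has no acidic site, and the tert-butyl ester should resist lactonisation to a 4-hydroxycoumarin.

Step 7
Reactants: 9 tert-butyl 3-[2-hydroxy-4,6-bis(benzyloxy)-5-{4-[5,7-bis(benzyloxy)-4-oxo-4H-chromen-2-yl]phenoxy}phenyl]-3-oxopropanoate; 10 4-(benzyloxy)benzaldehyde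
Product: 11 tert-butyl 2-[2-hydroxy-4,6-bis(benzyloxy)-5-{4-[5,7-bis(benzyloxy)-4-oxo-4H-chromen-2-yl]phenoxy}benzoyl]-3-[4-(benzyloxy)phenyl]prop-2-enoate (E/Z mixture, used as such)
Conditions: piperidine (20 mol%), AcOH (20 mol%), 4 Å molecular sieves, toluene, rt
Reagents that add atoms: none
Why: Knoevenagel condensation of the active methylene with the aryl aldehyde under buffered amine catalysis, with water removed by sieves and the temperature kept low so that uncatalysed ring closure should stay slow.

Step 8
Reactants: 11 tert-butyl 2-[2-hydroxy-4,6-bis(benzyloxy)-5-{4-[5,7-bis(benzyloxy)-4-oxo-4H-chromen-2-yl]phenoxy}benzoyl]-3-[4-(benzyloxy)phenyl]prop-2-enoate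
Product: 14 (2S)-5,7-bis(benzyloxy)-2-[4-(benzyloxy)phenyl]-6-{4-[5,7-bis(benzyloxy)-4-oxo-4H-chromen-2-yl]phenoxy}chroman-4-one, via 3-tert-butoxycarbonyl flavanone 12 (not isolated), via flavanone-3-carboxylic acid 13 (not isolated)
Conditions: thiourea from 9-amino-9-deoxy-epi-quinidine and 3,5-bis(trifluoromethyl)phenyl isothiocyanate (10 mol%), toluene, −25 °C; then TsOH·H2O (50 mol%), 80 °C
Reagents that add atoms: none
Why: The quinuclidine nitrogen of the catalyst deprotonates the one free phenol of 11 while the thiourea N–H pair hydrogen-bonds the 1,3-dicarbonyl unit, and the phenoxide adds to the benzylidene carbon to form O1–C2 and give 12; TsOH then cleaves the tert-butyl ester to 13, which loses CO2 to leave the C3 methylene. The closest known reaction is the cinchona-thiourea-catalysed intramolecular oxa-Michael addition of 2-hydroxyaryl alkylidene beta-keto esters with one-pot acid decarboxylation to flavanones. Ring C closes in a 6-endo-trig mode, which the doubly activated alkene makes easy. C2 is controlled by the catalyst alone, which exposes one alkene face to the tethered phenoxide (2S with the pseudo-enantiomer assumed above), and the C3 centre of 12 does not matter because decarboxylation erases it. The step needs enantioface selectivity and O-regioselectivity: the E and Z isomers interconvert by reversible conjugate addition and converge on one product, and because the oxygen ortho to the aryloxy group is benzylated, only the phenol para to it can close, giving the 6-aryloxy and not the 8-aryloxy flavanone. Low temperature in the first stage and acid in the second should suppress the retro-oxa-Michael opening that would racemise C2; partial loss of the chelated flavone 5-benzyl group under the acid would be harmless, since all benzyl groups are removed in step 9.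

Step 9
Reactants: 14 (2S)-5,7-bis(benzyloxy)-2-[4-(benzyloxy)phenyl]-6-{4-[5,7-bis(benzyloxy)-4-oxo-4H-chromen-2-yl]phenoxy}chroman-4-one
Product: 15 (2S)-5,7-dihydroxy-6-[4-(5,7-dihydroxy-4-oxo-4H-chromen-2-yl)phenoxy]-2-(4-hydroxyphenyl)chroman-4-one
Conditions: H2 (1 atm), 10% Pd/C, THF/MeOH, rt
Reagents that add atoms: none
Why: Hydrogenolysis of the five benzyl aryl ethers under neutral conditions, which should leave C2 unepimerised (no base), and the flavanone O1–C2 bond and the flavone C2'=C3' alkene intact if the reaction is stopped once debenzylation is complete.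

**Compound list**

1 | 2',4',6'-trihydroxyacetophenone | CC(=O)c1c(O)cc(O)cc1O | starting material
2 | 2'-hydroxy-4',6'-bis(benzyloxy)acetophenone | CC(=O)c1c(O)cc(OCc2ccccc2)cc1OCc1ccccc1 | intermediate
3 | potassium 3-acetyl-2,6-bis(benzyloxy)-4-hydroxyphenyl sulfate | CC(=O)c1c(O)cc(OCc2ccccc2)c(OS(=O)(=O)[O-])c1OCc1ccccc1.[K+] | intermediate
4 | 2',5'-dihydroxy-4',6'-bis(benzyloxy)acetophenone | CC(=O)c1c(O)cc(OCc2ccccc2)c(O)c1OCc1ccccc1 | intermediate
5 | 4-fluorobenzaldehyde | O=Cc1ccc(F)cc1 | starting material
6 | (E)-4-fluoro-2'-hydroxy-4',6'-bis(benzyloxy)chalcone | O=C(/C=C/c1ccc(F)cc1)c1c(O)cc(OCc2ccccc2)cc1OCc1ccccc1 | intermediate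
7 | 5,7-bis(benzyloxy)-4'-fluoroflavone | O=c1cc(-c2ccc(F)cc2)oc2cc(OCc3ccccc3)cc(OCc3ccccc3)c12 | intermediate
8 | 2'-hydroxy-4',6'-bis(benzyloxy)-5'-{4-[5,7-bis(benzyloxy)-4-oxo-4H-chromen-2-yl]phenoxy}acetophenone | CC(=O)c1c(O)cc(OCc2ccccc2)c(Oc2ccc(-c3cc(=O)c4c(OCc5ccccc5)cc(OCc5ccccc5)cc4o3)cc2)c1OCc1ccccc1 | intermediate
9 | tert-butyl 3-[2-hydroxy-4,6-bis(benzyloxy)-5-{4-[5,7-bis(benzyloxy)-4-oxo-4H-chromen-2-yl]phenoxy}phenyl]-3-oxopropanoate | CC(C)(C)OC(=O)CC(=O)c1c(O)cc(OCc2ccccc2)c(Oc2ccc(-c3cc(=O)c4c(OCc5ccccc5)cc(OCc5ccccc5)cc4o3)cc2)c1OCc1ccccc1 | intermediate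
10 | 4-(benzyloxy)benzaldehyde | O=Cc1ccc(OCc2ccccc2)cc1 | starting material
11 | tert-butyl 2-[2-hydroxy-4,6-bis(benzyloxy)-5-{4-[5,7-bis(benzyloxy)-4-oxo-4H-chromen-2-yl]phenoxy}benzoyl]-3-[4-(benzyloxy)phenyl]prop-2-enoate (E/Z mixture, E isomer written) | CC(C)(C)OC(=O)/C(=C/c1ccc(OCc2ccccc2)cc1)C(=O)c1c(O)cc(OCc2ccccc2)c(Oc2ccc(-c3cc(=O)c4c(OCc5ccccc5)cc(OCc5ccccc5)cc4o3)cc2)c1OCc1ccccc1 | intermediate
12 | tert-butyl (2S)-5,7-bis(benzyloxy)-2-[4-(benzyloxy)phenyl]-6-{4-[5,7-bis(benzyloxy)-4-oxo-4H-chromen-2-yl]phenoxy}-4-oxochromane-3-carboxylate (C3 epimers and enol) | O=C1C(C(=O)OC(C)(C)C)[C@@H](c2ccc(OCc3ccccc3)cc2)Oc2cc(OCc3ccccc3)c(Oc3ccc(-c4cc(=O)c5c(OCc6ccccc6)cc(OCc6ccccc6)cc5o4)cc3)c(OCc3ccccc3)c21 | intermediate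
13 | (2S)-5,7-bis(benzyloxy)-2-[4-(benzyloxy)phenyl]-6-{4-[5,7-bis(benzyloxy)-4-oxo-4H-chromen-2-yl]phenoxy}-4-oxochromane-3-carboxylic acid (C3 epimers) | O=C1C(C(=O)O)[C@@H](c2ccc(OCc3ccccc3)cc2)Oc2cc(OCc3ccccc3)c(Oc3ccc(-c4cc(=O)c5c(OCc6ccccc6)cc(OCc6ccccc6)cc5o4)cc3)c(OCc3ccccc3)c21 | intermediate
14 | (2S)-5,7-bis(benzyloxy)-2-[4-(benzyloxy)phenyl]-6-{4-[5,7-bis(benzyloxy)-4-oxo-4H-chromen-2-yl]phenoxy}chroman-4-one | O=C1C[C@@H](c2ccc(OCc3ccccc3)cc2)Oc2cc(OCc3ccccc3)c(Oc3ccc(-c4cc(=O)c5c(OCc6ccccc6)cc(OCc6ccccc6)cc5o4)cc3)c(OCc3ccccc3)c21 | intermediate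
15 | (2S)-5,7-dihydroxy-6-[4-(5,7-dihydroxy-4-oxo-4H-chromen-2-yl)phenoxy]-2-(4-hydroxyphenyl)chroman-4-one | O=C1C[C@@H](c2ccc(O)cc2)Oc2cc(O)c(Oc3ccc(-c4cc(=O)c5c(O)cc(O)cc5o4)cc3)c(O)c21 | target

**Step count and risks**

Total step count: 9. Longest linear sequence: 8 steps (steps 1, 3, 4, 5, 6, 7, 8, 9); step 2 lies on the shorter branch that joins at step 5.

Steps most likely to fail:

Step 5. The substitution may be too slow: C4'–F is activated only through the vinylogous chromone carbonyl and the attacking phenoxide is flanked by two benzyloxy groups. A slow reaction would let arylation at the chelated phenol or air oxidation of the hydroquinone compete. The fallback replaces SNAr by a copper-catalysed Ullmann ether coupling. It sets out from 2, which is condensed with 4-iodobenzaldehyde (KOH, EtOH/THF, rt) to (E)-4-iodo-2'-hydroxy-4',6'-bis(benzyloxy)chalcone F1. This is cyclised oxidatively (I2 cat., DMSO, 120 °C) to 5,7-bis(benzyloxy)-4'-iodoflavone F2. F2 is coupled with 4 using CuI (monovalent copper, 10 mol%), picolinic acid (20 mol%) and K3PO4 in DMSO at 90 °C, a ligand system suited to ortho,ortho'-disubstituted phenols, and the route is rejoined at 8.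

Step 8. Enantioface discrimination may be poor or the addition sluggish, because the benzyloxy group ortho to the ketone twists the aroyl group out of conjugation and may weaken the two-point thiourea binding; background closure by the amine could also erode selectivity. The fallback changes the mode of activation from hydrogen-bond and Brønsted-base organocatalysis to chelating chiral Lewis-acid catalysis. Starting from 11, the beta-keto ester is bound to divalent nickel in a complex of Ni(CF3COCHCOCH3)2·2H2O with a C2-symmetric chiral N,N'-dioxide ligand (pipecolic acid 2,6-diisopropylanilide type, antipode chosen for 2S) in toluene at rt. The same oxa-Michael closure then takes place inside the metal chelate, followed by the same TsOH decarboxylation. The route is rejoined at 14 through 12 and 13 (no new compound, F0).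

Step 2. Conversion may be low, because the lipophilic dibenzyl ether phenoxide dissolves poorly in the aqueous persulfate medium and over-oxidation can consume product. The fallback installs the oxygen through a quinone. Starting from 2, Teuber oxidation with ON(SO3K)2 (KH2PO4 buffer, acetone/water, rt) should give 2-acetyl-3,5-bis(benzyloxy)-1,4-benzoquinone F3. Reduction with Na2S2O4 (EtOAc/water, rt) then returns the route to 4.

**Further compounds**

F1 | step 5 | (E)-4-iodo-2'-hydroxy-4',6'-bis(benzyloxy)chalcone | O=C(/C=C/c1ccc(I)cc1)c1c(O)cc(OCc2ccccc2)cc1OCc1ccccc1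
F2 | step 5 | 5,7-bis(benzyloxy)-4'-iodoflavone | O=c1cc(-c2ccc(I)cc2)oc2cc(OCc3ccccc3)cc(OCc3ccccc3)c12
F0 | step 8 | none | none
F3 | step 2 | 2-acetyl-3,5-bis(benzyloxy)-1,4-benzoquinone | CC(=O)C1=C(OCc2ccccc2)C(=O)C(OCc2ccccc2)=CC1=O
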